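**Retrosynthesis**
1. The target comes from hydrogenolysis of a tetra-O-benzyl sesquilignan.
2. The second THF ring comes from a lactol. The lactol comes from one-carbon homologation (methoxymethylene Wittig) of a 3-oxo-THF, which comes from reductive N–O cleavage of an isoxazoline.
3. The first THF ring and the isoxazoline form together, in the key step, by intramolecular nitrile-oxide/(E)-cinnamyl-ether 1,3-dipolar cycloaddition of an α-aryl-α-alkoxy aldoxime.
4. The oxime carbinol centre comes from (R)-glyceraldehyde acetonide plus a syringyl Grignard. The cinnamyl unit carries the erythro guaiacylglycerol β-ether, made from (S)-glyceraldehyde acetonide plus a guaiacyl Grignard and joined to 4-fluoro-3-methoxybenzaldehyde by SNAr.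
5. Ring order: glycerol ether, then cinnamyl ether, then cycloaddition (THF + isoxazoline), then second THF (lactol reduction), then deprotection.

Assumptions:
- (R)- and (S)-2,3-O-isopropylideneglyceraldehyde (from D-mannitol and L-ascorbic acid) are the chiral pool inputs.
- Aryl Grignard additions give the Felkin anti adduct as the major, chromatographically separable diastereomer.
- The cycloaddition places the C7 aryl trans to the new C–C bond.
- The aldehyde α-carbon can epimerize, so the cis-fused lactol acts as the thermodynamic sink.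

---

**Step 1**
Reactants: 1, 4-bromo-2-methoxyphenol
Product: 2, 1-(benzyloxy)-4-bromo-2-methoxybenzene
Conditions: BnBr, K2CO3, DMF, 60 °C
Reagents that add atoms: benzyl bromide, BrCc1ccccc1
Why: Williamson O-benzylation protects the phenol so a Grignard can be made.

**Step 2**
Reactants: 2; 3, (S)-2,3-O-isopropylideneglyceraldehyde
Product: 4, (R)-[4-(benzyloxy)-3-methoxyphenyl][(4S)-2,2-dimethyl-1,3-dioxolan-4-yl]methanol (anti)
Conditions: Mg, THF, reflux; then 3, –20 °C to rt; separate diastereomers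
Reagents that add atoms: none
Why: Felkin–Anh addition of ArMgBr to the chiral α,β-dialkoxy aldehyde sets the (7R,8S) erythro (anti) relationship (Grignard addition).

**Step 3**
Reactant: 4
Product: 5, benzyl ether of 4 (C7-OBn)
Conditions: NaH, BnBr, TBAI (cat.), DMF, 0 °C to rt
Reagents that add atoms: benzyl bromide, BrCc1ccccc1
Why: Williamson etherification leaves both stereocentres untouched.

**Step 4**
Reactant: 5
Product: 6, (1R,2S)-1-(benzyloxy)-1-[4-(benzyloxy)-3-methoxyphenyl]propane-2,3-diol
Conditions: 60% aq. AcOH, 40 °C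
Reagents that add atoms: water, O
Why: Mild acetonide hydrolysis exposes the C8/C9 diol.

**Step 5**
Reactant: 6
Product: 7, (1R,2S)-1,3-bis(benzyloxy)-1-[4-(benzyloxy)-3-methoxyphenyl]propan-2-ol
Conditions: Bu2SnO, toluene, reflux (Dean–Stark); then BnBr, CsF, DMF, rt
Reagents that add atoms: benzyl bromide, BrCc1ccccc1
Why: The stannylene acetal directs benzylation to the primary OH (Sn-mediated regioselective alkylation), leaving the C8 secondary OH free.

**Step 6**
Reactants: 7; 8, 4-fluoro-3-methoxybenzaldehyde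
Product: 9, 4-({(2S,3R)-1,3-bis(benzyloxy)-3-[4-(benzyloxy)-3-methoxyphenyl]propan-2-yl}oxy)-3-methoxybenzaldehyde
Conditions: NaH, DMF, 0 °C; then 8, 60 °C
Reagents that add atoms: none
Why: SNAr of the C8 alkoxide onto the aldehyde-activated fluoroarene forms the aryl ether without touching the C8–O bond, so the erythro (7R,8S) configuration is retained.

**Step 7**
Reactant: 9
Product: 10, ethyl (E)-3-[aryl]acrylate (aryl = 4-O-glycerol ether of 3-methoxyphenyl, as in 9)
Conditions: (EtO)2P(O)CH2CO2Et, NaH, THF, 0 °C to rt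
Reagents that add atoms: triethyl phosphonoacetate, CCOC(=O)CP(=O)(OCC)OCC
Why: Horner–Wadsworth–Emmons olefination gives the E-enoate.

**Step 8**
Reactant: 10
Product: 11, (E)-3-[aryl]prop-2-en-1-ol
Conditions: DIBAL-H (2.5 equiv), CH2Cl2, –78 °C
Reagents that add atoms: none
Why: DIBAL reduces the ester to the allylic alcohol and leaves the benzyl ethers and the alkene intact.

**Step 9**
Reactant: 11
Product: 12, (E)-cinnamyl bromide of the same aryl
Conditions: PPh3, CBr4, CH2Cl2, 0 °C; crude used at once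
Reagents that add atoms: carbon tetrabromide, BrC(Br)(Br)Br
Why: Neutral Appel bromination avoids acid-mediated ionisation of the electron-rich allylic system.

**Step 10**
Reactant: 13, 4-bromo-2,6-dimethoxyphenol
Product: 14, 2-(benzyloxy)-5-bromo-1,3-dimethoxybenzene
Conditions: BnBr, K2CO3, DMF, 60 °C
Reagents that add atoms: benzyl bromide, BrCc1ccccc1
Why: O-Benzylation protects the syringyl phenol.

**Step 11**
Reactants: 14; 15, (R)-2,3-O-isopropylideneglyceraldehyde
Product: 16, (S)-[4-(benzyloxy)-3,5-dimethoxyphenyl][(4R)-2,2-dimethyl-1,3-dioxolan-4-yl]methanol (anti)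
Conditions: Mg, THF, reflux; then 15, –20 °C to rt; separate diastereomers
Reagents that add atoms: none
Why: Felkin anti addition to the (R) aldehyde fixes the carbinol as (S), which has the spatial arrangement of the syringyl-bearing core carbon (C7′, R) in the target; the glyceraldehyde stereocentre is erased in Step 13.

**Step 12**
Reactants: 16, 12
Product: 17, tether ether (acetonide, C7-O-(E)-cinnamyl)
Conditions: NaH, TBAI (cat.), THF/DMF 4:1, 0 °C to rt
Reagents that add atoms: none
Why: Williamson etherification of the carbinol alkoxide with the allylic bromide has no stereochemical consequence at the carbinol.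

**Step 13**
Reactant: 17
Product: 18, (S)-2-{(E)-3-[aryl]allyloxy}-2-[4-(benzyloxy)-3,5-dimethoxyphenyl]acetaldehyde
Conditions: H5IO6, EtOAc, 0 °C to rt; used immediately
Reagents that add atoms: none
Why: Periodic acid hydrolyses the terminal acetonide and cleaves the resulting diol, destroying the glyceraldehyde centre and retaining the carbinol centre.

**Step 14**
Reactant: 18
Product: 19, the aldoxime of 18
Conditions: NH2OH·HCl, NaOAc, EtOH/H2O, rt
Reagents that add atoms: hydroxylamine, NO
Why: Condensation under mild buffered conditions limits α-epimerization.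

**Step 15 (key step)**
Reactant: 19
Product: 20, tetrahydrofuro[3,4-c]isoxazoline (C=N carbon in the THF ring; syringyl aryl on the THF carbon; guaiacyl-OR aryl on the isoxazoline O–CH; both aryls exo; stereochemistry as in the SMILES)
Conditions: aq. NaOCl, Et3N (cat.), CH2Cl2, 0 °C, 0.02 M
Reagents that add atoms: none
Why: The in-situ nitrile oxide undergoes intramolecular 1,3-dipolar [3+2] cycloaddition, forming the THF ring and the isoxazoline in one step. The 3-atom tether forces the fused mode. The E-alkene makes the guaiacyl-aryl/ring-bond relationship trans. The carbinol aryl steers the alkene to the opposite face, so the syringyl aryl ends up trans to the new C–C bond.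

**Step 16**
Reactant: 20
Product: 21, 2-[4-(benzyloxy)-3,5-dimethoxyphenyl]-4-[(R)-hydroxy(aryl)methyl]oxolan-3-one (stereochemistry as in the SMILES)
Conditions: H2 (1 atm), Raney Ni, B(OH)3, MeOH/H2O 5:1, rt
Reagents that add atoms: water, O (supplies the ketone oxygen after imine hydrolysis)
Why: Reductive N–O cleavage gives a β-hydroxy imine, which hydrolyses to the β-hydroxy ketone; the buffered conditions suppress β-elimination, and the 2,4-trans arrangement is the thermodynamically preferred one.

**Step 17**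
Reactant: 21
Product: 22, TES ether of 21
Conditions: TESOTf, 2,6-lutidine, CH2Cl2, –78 °C
Reagents that add atoms: triethylsilyl triflate, CC[Si](CC)(CC)OS(=O)(=O)C(F)(F)F
Why: Silylation protects the benzylic OH against retro-aldol and elimination in the next basic step.

**Step 18**
Reactant: 22
Product: 23, exocyclic methyl enol ether (C=CH–OMe at the former ketone carbon)
Conditions: Ph3P+CH2OMe Cl–, KOt-Bu, THF, 0 °C to rt
Reagents that add atoms: (methoxymethyl)triphenylphosphonium chloride, COC[P+](c1ccccc1)(c1ccccc1)c1ccccc1.[Cl-]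
Why: Wittig methoxymethylenation homologates the ketone by one carbon, supplying the second ring's CH2–O carbon.

**Step 19**
Reactant: 23
Product: 24, lactol (anomeric mixture) of the cis-fused bis-THF
Conditions: 2 M HCl/THF 1:4, 0 °C to rt
Reagents that add atoms: water, O
Why: Enol-ether hydrolysis gives an epimerizable aldehyde; TES loss frees the benzylic OH, and only the cis-disposed epimer closes to the lactol, which is the thermodynamic sink and sets the cis ring fusion.

**Step 20**
Reactant: 24
Product: 25, tetra-O-benzyl sesquilignan (exo,exo furofuran)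
Conditions: Et3SiH, BF3·OEt2, CH2Cl2, –78 to –20 °C
Reagents that add atoms: none
Why: Ionic (oxocarbenium) reduction of the lactol gives the CH2 of the second THF, so no new stereocentre is created.

**Step 21**
Reactant: 25
Product: 26, target
Conditions: H2 (1 atm), Pd(OH)2/C, EtOAc/MeOH, rt, short reaction time
Reagents that add atoms: none
Why: Hydrogenolysis removes the four benzyl groups; no stereocentre is touched.

---

**Compound list**

| # | Name | SMILES | Role |
|---|---|---|---|
| 1 | 4-bromo-2-methoxyphenol | COc1cc(Br)ccc1O | starting material |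
| 2 | 1-(benzyloxy)-4-bromo-2-methoxybenzene | COc1cc(Br)ccc1OCc1ccccc1 | intermediate |
| 3 | (S)-2,3-O-isopropylideneglyceraldehyde | O=C[C@@H]1COC(C)(C)O1 | starting material |
| 4 | (R)-aryl[(4S)-dioxolan-4-yl]methanol (anti adduct, Ar = 4-OBn-3-OMe-C6H3) | COc1cc(ccc1OCc2ccccc2)[C@@H](O)[C@@H]1COC(C)(C)O1 | intermediate |
| 5 | C7-benzyl ether of 4 | COc1cc(ccc1OCc2ccccc2)[C@@H](OCc2ccccc2)[C@@H]1COC(C)(C)O1 | intermediate |
| 6 | (1R,2S)-1-(benzyloxy)-1-aryl-propane-2,3-diol | COc1cc(ccc1OCc2ccccc2)[C@@H](OCc2ccccc2)[C@@H](O)CO | intermediate |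
| 7 | (1R,2S)-1,3-bis(benzyloxy)-1-aryl-propan-2-ol | COc1cc(ccc1OCc2ccccc2)[C@@H](OCc2ccccc2)[C@@H](O)COCc2ccccc2 | intermediate |
| 8 | 4-fluoro-3-methoxybenzaldehyde | COc1cc(C=O)ccc1F | starting material |
| 9 | 4-(erythro-glycerol ether)-3-methoxybenzaldehyde | COc1cc(ccc1OCc2ccccc2)[C@@H](OCc2ccccc2)[C@H](COCc2ccccc2)Oc2ccc(C=O)cc2OC | intermediate |
| 10 | ethyl (E)-cinnamate of 9 | COc1cc(ccc1OCc2ccccc2)[C@@H](OCc2ccccc2)[C@H](COCc2ccccc2)Oc2ccc(/C=C/C(=O)OCC)cc2OC | intermediate |
| 11 | (E)-cinnamyl alcohol | COc1cc(ccc1OCc2ccccc2)[C@@H](OCc2ccccc2)[C@H](COCc2ccccc2)Oc2ccc(/C=C/CO)cc2OC | intermediate |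
| 12 | (E)-cinnamyl bromide | COc1cc(ccc1OCc2ccccc2)[C@@H](OCc2ccccc2)[C@H](COCc2ccccc2)Oc2ccc(/C=C/CBr)cc2OC | intermediate |
| 13 | 4-bromo-2,6-dimethoxyphenol | COc1cc(Br)cc(OC)c1O | starting material |
| 14 | 2-(benzyloxy)-5-bromo-1,3-dimethoxybenzene | COc1cc(Br)cc(OC)c1OCc1ccccc1 | intermediate |
| 15 | (R)-2,3-O-isopropylideneglyceraldehyde | O=C[C@H]1COC(C)(C)O1 | starting material |
| 16 | (S)-aryl[(4R)-dioxolan-4-yl]methanol (Ar = 4-OBn-3,5-(OMe)2C6H2) | COc1cc(cc(OC)c1OCc2ccccc2)[C@H](O)[C@H]1COC(C)(C)O1 | intermediate |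
| 17 | tether ether (acetonide, O-cinnamyl) | COc1cc(ccc1OCc2ccccc2)[C@@H](OCc2ccccc2)[C@H](COCc2ccccc2)Oc2ccc(/C=C/CO[C@@H](c3cc(OC)c(OCc4ccccc4)c(OC)c3)[C@H]3COC(C)(C)O3)cc2OC | intermediate |
| 18 | α-aryl-α-cinnamyloxy acetaldehyde | COc1cc(ccc1OCc2ccccc2)[C@@H](OCc2ccccc2)[C@H](COCc2ccccc2)Oc2ccc(/C=C/CO[C@@H](c3cc(OC)c(OCc4ccccc4)c(OC)c3)C=O)cc2OC | intermediate |
| 19 | aldoxime of 18 | COc1cc(ccc1OCc2ccccc2)[C@@H](OCc2ccccc2)[C@H](COCc2ccccc2)Oc2ccc(/C=C/CO[C@@H](c3cc(OC)c(OCc4ccccc4)c(OC)c3)/C=N/O)cc2OC | intermediate |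
| 20 | furo[3,4-c]isoxazoline (cycloadduct) | COc1cc(ccc1OCc2ccccc2)[C@@H](OCc2ccccc2)[C@H](COCc2ccccc2)Oc2ccc(cc2OC)[C@@H]3ON=C4[C@H](c5cc(OC)c(OCc6ccccc6)c(OC)c5)OC[C@@H]34 | intermediate |
| 21 | β-hydroxy 3-oxo-THF | COc1cc(ccc1OCc2ccccc2)[C@@H](OCc2ccccc2)[C@H](COCc2ccccc2)Oc2ccc(cc2OC)[C@H](O)[C@@H]3CO[C@@H](c4cc(OC)c(OCc5ccccc5)c(OC)c4)C3=O | intermediate |
| 22 | TES ether of 21 | COc1cc(ccc1OCc2ccccc2)[C@@H](OCc2ccccc2)[C@H](COCc2ccccc2)Oc2ccc(cc2OC)[C@H](O[Si](CC)(CC)CC)[C@@H]3CO[C@@H](c4cc(OC)c(OCc5ccccc5)c(OC)c4)C3=O | intermediate |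
| 23 | exocyclic methyl enol ether (E/Z mixture) | COc1cc(ccc1OCc2ccccc2)[C@@H](OCc2ccccc2)[C@H](COCc2ccccc2)Oc2ccc(cc2OC)[C@H](O[Si](CC)(CC)CC)[C@@H]3CO[C@@H](c4cc(OC)c(OCc5ccccc5)c(OC)c4)C3=COC | intermediate |
| 24 | lactol (anomeric mixture) | COc1cc(ccc1OCc2ccccc2)[C@@H](OCc2ccccc2)[C@H](COCc2ccccc2)Oc2ccc(cc2OC)[C@@H]3OC(O)[C@@H]4[C@H]3CO[C@H]4c5cc(OC)c(OCc6ccccc6)c(OC)c5 | intermediate |
| 25 | tetra-O-benzyl derivative of the target | COc1cc(ccc1OCc2ccccc2)[C@@H](OCc2ccccc2)[C@H](COCc2ccccc2)Oc2ccc(cc2OC)[C@@H]3OC[C@@H]4[C@H]3CO[C@H]4c5cc(OC)c(OCc6ccccc6)c(OC)c5 | intermediate |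
| 26 | target | COc1cc([C@@H](O)[C@H](CO)Oc2ccc([C@@H]3OC[C@@H]4[C@H]3CO[C@H]4c3cc(OC)c(O)c(OC)c3)cc2OC)ccc1O | target |

---

**Totals**
- Total steps: 21.
- Longest linear sequence: 19 steps (1→2→4→5→6→7→9→10→11→12→17→18→19→20→21→22→23→24→25→26).

**Three steps most likely to fail**
1. **Step 15, cycloaddition.** Hypochlorite may chlorinate the electron-rich arenes, and the facial selectivity at the carbinol is only moderate.
   - Fallback: generate the nitrile oxide from the corresponding primary nitro compound by Mukaiyama dehydration (PhNCO, Et3N), which avoids hypochlorite.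
   - Any diastereomers are separable at the ketone stage (21).
2. **Step 18, Wittig methoxymethylenation.** The ketone is enolizable and sits next to β-silyloxy and α-alkoxy centres.
   - Fallback: Petasis/Tebbe methylenation, then 9-BBN hydroboration/oxidation and Dess–Martin oxidation, to reach the same epimerizable aldehyde and lactol.
3. **Step 20, Et3SiH/BF3 reduction.** The Lewis acid may ionize the electron-rich benzylic ethers.
   - Fallback: NaBH4 reduction of the lactol to the diol, then primary-selective tosylation and NaH Williamson cyclization, which retains the benzylic stereocentre.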